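Numbering is that of chroman-2-one (O1, C2, C3, C4, C4a, C5–C8, C8a): ring A is the benzo ring, ring B the lactone, ring C the guaiacyl group on C4, and ring D the guaiacyl end of the C5 styryl group.
Retrosynthetic cuts, in order: C5–vinyl (Heck), C3–C4 (carbene C–H insertion, opens ring B), O1–C2 (esterification), C4–C4a (Friedel–Crafts acylation, with the carbonyl later reduced to CH2).
Enabling feature: C4 is a CH between C4a of ring A and C1' of ring C. With C3–C4 removed it becomes a doubly benzylic CH2 with two enantiotopic hydrogens, ortho to O1, and a diazoacetyl group on O1 puts the carbene carbon C3 within reach through a six-membered transition state.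
Forward: rings A and C are bought and joined as a benzophenone, whose chelated C8a hydroxyl stays free while the other two phenols become pivalates. Deoxygenation, O1 bromoacetylation and diazo formation give the precursor, ring B closes in the key step, ring D is added at the C5 bromide, and deacylation with re-closure of ring B ends the route.
Stereochemistry: C4 (R), the only stereocentre, is created when the chiral dirhodium carboxamidate selects the pro-R hydrogen and replaces it with retention. The E alkene follows from the syn-addition/syn-elimination course of the Heck reaction.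

Key step: step 6

Assumption: no direct analogue fixes the sense of induction in step 6, so the route is written with Rh2(5S-MEPY)4 giving the R centre; the equally available Rh2(5R-MEPY)4 would replace it, with nothing else changed, if the opposite hydrogen proves to be selected.

Step 1
Reactants: 1 5-bromoresorcinol; 2 vanillic acid (4-hydroxy-3-methoxybenzoic acid)
Product: 3 (2-bromo-4,6-dihydroxyphenyl)(4-hydroxy-3-methoxyphenyl)methanone
Conditions: P2O5 in MeSO3H (1:10 w/w), slight excess of 1, 70 °C; then ice–water
Reagents that add atoms: none
Why: Friedel–Crafts acylation by the acylium ion drawn from the free acid is standard for resorcinols; 5-substituted resorcinols such as orcinol react para to one hydroxyl and ortho to the other, which here is the carbon next to bromine, and the chelated ketone formed is too deactivated to react twice.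

Step 2
Reactants: 3 (2-bromo-4,6-dihydroxyphenyl)(4-hydroxy-3-methoxyphenyl)methanone
Product: 4 3-bromo-5-hydroxy-4-[3-methoxy-4-(pivaloyloxy)benzoyl]phenyl pivalate
Conditions: PivCl (2.1 equiv), Et3N, CH2Cl2, −10 to 0 °C
Reagents that add atoms: pivaloyl chloride, CC(C)(C)C(=O)Cl
Why: Chemoselective O-acylation, in which the future C8a hydroxyl is locked in a six-membered hydrogen bond to the ketone and shielded by the aroyl group, so the bulky acid chloride should esterify only the two free phenols, the same discrimination that allows selective 4-O-derivatisation of 2,4-dihydroxybenzophenones.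

Step 3
Reactants: 4 3-bromo-5-hydroxy-4-[3-methoxy-4-(pivaloyloxy)benzoyl]phenyl pivalate
Product: 5 3-bromo-5-hydroxy-4-[3-methoxy-4-(pivaloyloxy)benzyl]phenyl pivalate
Conditions: Et3SiH (3 equiv), TFA, CH2Cl2, 0 °C to rt
Reagents that add atoms: none
Why: Ionic hydrogenation of a diaryl ketone, in which protonation and hydride transfer from the silane occur twice, the second time through a benzhydryl cation stabilised by the ortho hydroxyl, while the aryl pivalates, the methyl ether and the bromide (meta to both ring A oxygens and so not prone to protodebromination) are inert to TFA.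

Step 4
Reactants: 5 3-bromo-5-hydroxy-4-[3-methoxy-4-(pivaloyloxy)benzyl]phenyl pivalate
Product: 6 3-bromo-2-[3-methoxy-4-(pivaloyloxy)benzyl]-5-(pivaloyloxy)phenyl bromoacetate
Conditions: BrCH2COBr (1.3 equiv), pyridine, CH2Cl2, 0 °C
Reagents that add atoms: bromoacetyl bromide, BrCC(=O)Br
Why: Pyridine-promoted O-acylation of a phenol by an acid bromide is fast even next to an ortho benzyl group, and at 0 °C acylation outpaces any displacement of the alkyl bromide.

Step 5
Reactants: 6 3-bromo-2-[3-methoxy-4-(pivaloyloxy)benzyl]-5-(pivaloyloxy)phenyl bromoacetate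
Product: 7 3-bromo-2-[3-methoxy-4-(pivaloyloxy)benzyl]-5-(pivaloyloxy)phenyl diazoacetate
Conditions: N,N'-ditosylhydrazine (2 equiv), DBU (5 equiv), THF, 0 °C
Reagents that add atoms: N,N'-ditosylhydrazine, Cc1ccc(cc1)S(=O)(=O)NNS(=O)(=O)c1ccc(C)cc1
Why: Established conversion of bromoacetates into diazoacetates, in which the reagent is N-alkylated by the bromoacetate and DBU then eliminates both sulfinate groups to leave the diazo group, all at 0 °C, where the aryl esters should not be attacked.

Step 6
Reactants: 7 3-bromo-2-[3-methoxy-4-(pivaloyloxy)benzyl]-5-(pivaloyloxy)phenyl diazoacetate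
Product: 8 (R)-5-bromo-4-[3-methoxy-4-(pivaloyloxy)phenyl]-2-oxochroman-7-yl pivalate
Conditions: Rh2(5S-MEPY)4, dirhodium tetrakis[methyl (5S)-2-oxopyrrolidine-5-carboxylate] (2 mol %), CH2Cl2, reflux, 7 added by syringe pump over 10 h at high dilution
Reagents that add atoms: none
Why: Proposed new method: loss of N2 from 7 at an axial site of the dirhodium core gives an electrophilic rhodium carbene at C3, which engages one C4–H bond in a concerted, asynchronous three-centre event (hydride shift and C3–C4 bond formation) with retention at C4, the developing positive charge being shared by rings A and C. The closest known reaction type is the dirhodium carboxamidate-catalysed enantioselective intramolecular C–H insertion of alkyl diazoacetates to gamma-lactones and, in constrained cases, delta-lactones; an aryl diazoacetate inserting into a diarylmethane CH2 has not been shown. Ring B closes by 1,6-insertion through the six-membered array C3, C2, O1, C8a, C4a, C4, which is favoured here because O1, C8a, C4a and C4 are already coplanar in ring A and because no sp3 C–H bond is available for the normally preferred five-membered closure, whose fifth atom could only be the arene carbon C8 or C4a. C4 is controlled by the catalyst alone: the two ligand ester groups that overhang each rhodium face block adjacent quadrants, so rings A and C fit in only one orientation, which presents the pro-R hydrogen to C3, and its replacement with retention gives (R)-8. Insertion must outrun aromatic substitution at C8, Buchner addition to ring C and carbene dimerisation; the pivalates on the C7 and ring C oxygens lower the nucleophilicity of both arenes, the carboxamidate ligands temper the carbene in favour of C–H insertion, the C5 bromine presses the benzyl group towards O1, and slow addition keeps the diazo concentration low. C5 carries bromine at this stage because a styryl double bond would trap the carbene faster than the C–H bond does.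

Step 7
Reactants: 9 2-methoxy-4-vinylphenol
Product: 10 2-methoxy-4-vinylphenyl pivalate
Conditions: PivCl (1.1 equiv), Et3N, DMAP (cat.), CH2Cl2, 0 °C to rt
Reagents that add atoms: pivaloyl chloride, CC(C)(C)C(=O)Cl
Why: Routine DMAP-catalysed acylation masks the phenol, which curbs polymerisation of the vinylphenol and keeps a nucleophilic phenoxide away from the lactone during the coupling.

Step 8
Reactants: 8 (R)-5-bromo-4-[3-methoxy-4-(pivaloyloxy)phenyl]-2-oxochroman-7-yl pivalate; 10 2-methoxy-4-vinylphenyl pivalate
Product: 11 (R)-4-[3-methoxy-4-(pivaloyloxy)phenyl]-5-{(E)-2-[3-methoxy-4-(pivaloyloxy)phenyl]ethenyl}-2-oxochroman-7-yl pivalate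
Conditions: Pd2(dba)3 (2.5 mol %), [HP(t-Bu)3]BF4 (10 mol %), Cy2NMe (1.5 equiv), 1,4-dioxane, 70 °C
Reagents that add atoms: none
Why: Heck reaction, in which zerovalent palladium bearing bulky, electron-rich P(t-Bu)3 inserts into ortho-substituted aryl bromides at moderate temperature, syn carbopalladation at the terminal styrene carbon and syn beta-hydride elimination give the E stilbene, and the hindered amine is too weak a base and too poor a nucleophile to disturb the lactone, the pivalates or C4.

Step 9
Reactants: 11 (R)-4-[3-methoxy-4-(pivaloyloxy)phenyl]-5-{(E)-2-[3-methoxy-4-(pivaloyloxy)phenyl]ethenyl}-2-oxochroman-7-yl pivalate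
Product: 12 methyl (R)-3-{2,4-dihydroxy-6-[(E)-2-(4-hydroxy-3-methoxyphenyl)ethenyl]phenyl}-3-(4-hydroxy-3-methoxyphenyl)propanoate
Conditions: K2CO3 (6 equiv), degassed MeOH–THF, Ar, 0 °C to rt; pH 6 buffer work-up, crude carried on
Reagents that add atoms: methanol, CO
Why: Base-mediated transesterification cleaves the three aryl pivalates and, unavoidably, the aryl ester bond O1–C2 of ring B to the methyl ester, while C4 has neither an acidic hydrogen nor a leaving group, so its configuration is untouched, and exclusion of oxygen protects the phenoxides.

Step 10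
Reactants: 12 methyl (R)-3-{2,4-dihydroxy-6-[(E)-2-(4-hydroxy-3-methoxyphenyl)ethenyl]phenyl}-3-(4-hydroxy-3-methoxyphenyl)propanoate
Product: 13 (R)-7-hydroxy-4-(4-hydroxy-3-methoxyphenyl)-5-[(E)-2-(4-hydroxy-3-methoxyphenyl)ethenyl]chroman-2-one (CNP0277187.1)
Conditions: p-TsOH·H2O (10 mol %), THF–toluene, 4 Å molecular sieves, 60 °C, Ar, dark
Reagents that add atoms: none
Why: Acid-catalysed lactonisation (intramolecular transesterification) re-forms ring B through the only hydroxyl ortho to the side chain, and because the C4 aryl group and the flanking C5 styryl group compress the ester towards that hydroxyl, catalytic acid at moderate temperature should suffice and spare the 4-hydroxystilbene.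

Compound list
1 | 5-bromoresorcinol | Oc1cc(O)cc(Br)c1 | starting material
2 | vanillic acid | COc1cc(C(=O)O)ccc1O | starting material
3 | (2-bromo-4,6-dihydroxyphenyl)(4-hydroxy-3-methoxyphenyl)methanone | COc1cc(C(=O)c2c(O)cc(O)cc2Br)ccc1O | intermediate
4 | 3-bromo-5-hydroxy-4-[3-methoxy-4-(pivaloyloxy)benzoyl]phenyl pivalate | COc1cc(C(=O)c2c(O)cc(OC(=O)C(C)(C)C)cc2Br)ccc1OC(=O)C(C)(C)C | intermediate
5 | 3-bromo-5-hydroxy-4-[3-methoxy-4-(pivaloyloxy)benzyl]phenyl pivalate | COc1cc(Cc2c(O)cc(OC(=O)C(C)(C)C)cc2Br)ccc1OC(=O)C(C)(C)C | intermediate
6 | 3-bromo-2-[3-methoxy-4-(pivaloyloxy)benzyl]-5-(pivaloyloxy)phenyl bromoacetate | COc1cc(Cc2c(OC(=O)CBr)cc(OC(=O)C(C)(C)C)cc2Br)ccc1OC(=O)C(C)(C)C | intermediate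
7 | 3-bromo-2-[3-methoxy-4-(pivaloyloxy)benzyl]-5-(pivaloyloxy)phenyl diazoacetate | [N-]=[N+]=CC(=O)Oc1cc(OC(=O)C(C)(C)C)cc(Br)c1Cc1ccc(OC(=O)C(C)(C)C)c(OC)c1 | intermediate
8 | (R)-5-bromo-4-[3-methoxy-4-(pivaloyloxy)phenyl]-2-oxochroman-7-yl pivalate | O=C1C[C@H](c2ccc(OC(=O)C(C)(C)C)c(OC)c2)c2c(Br)cc(OC(=O)C(C)(C)C)cc2O1 | intermediate
9 | 2-methoxy-4-vinylphenol | COc1cc(C=C)ccc1O | starting material
10 | 2-methoxy-4-vinylphenyl pivalate | COc1cc(C=C)ccc1OC(=O)C(C)(C)C | intermediate
11 | (R)-4-[3-methoxy-4-(pivaloyloxy)phenyl]-5-{(E)-2-[3-methoxy-4-(pivaloyloxy)phenyl]ethenyl}-2-oxochroman-7-yl pivalate | COc1cc(/C=C/c2cc(OC(=O)C(C)(C)C)cc3c2[C@@H](c2ccc(OC(=O)C(C)(C)C)c(OC)c2)CC(=O)O3)ccc1OC(=O)C(C)(C)C | intermediate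
12 | methyl (R)-3-{2,4-dihydroxy-6-[(E)-2-(4-hydroxy-3-methoxyphenyl)ethenyl]phenyl}-3-(4-hydroxy-3-methoxyphenyl)propanoate | COc1cc(/C=C/c2cc(O)cc(O)c2[C@@H](c2ccc(O)c(OC)c2)CC(=O)OC)ccc1O | intermediate
13 | (R)-7-hydroxy-4-(4-hydroxy-3-methoxyphenyl)-5-[(E)-2-(4-hydroxy-3-methoxyphenyl)ethenyl]chroman-2-one | COc1cc(/C=C/c2cc(O)cc3c2[C@@H](c2ccc(O)c(OC)c2)CC(=O)O3)ccc1O | target

Total step count: 10. Longest linear sequence: 9 (steps 1–6 and 8–10; step 7 is a side branch).

Steps most likely to fail

1. Step 6 (proposed new method). The carbene may be diverted into aromatic substitution or cycloaddition on ring A or ring C. It may also dimerise, or insert with poor discrimination between the two enantiotopic hydrogens. The fallback uses known chemistry, sets out from 4 and returns at 8. (Triphenylphosphoranylidene)ketene in refluxing toluene acylates the chelated phenol of 4. The ester ylide so formed closes on the ketone by intramolecular Wittig olefination to give the 4-arylcoumarin 5-bromo-4-[3-methoxy-4-(pivaloyloxy)phenyl]-2-oxo-2H-chromen-7-yl pivalate F1. Asymmetric conjugate reduction of F1 follows, with ligated CuH generated from CuCl, NaOt-Bu, DTBM-SEGPHOS of the handedness that gives the R centre, and pinacolborane in toluene. This reaction is established for 4-arylcoumarins and should deliver 8.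

2. Step 1. C-acylation next to bromine may be slow, so that O-acylation, self-esterification of vanillic acid or attack at the carbon between the two hydroxyls takes over. The fallback sets out from 1 and returns at 5, by-passing 3 and 4. Compound 1, in threefold excess, is benzylated with commercial vanillyl alcohol under acid catalysis (cat. p-TsOH, MeCN, rt). The quinone-methide-like cation from this alcohol is smaller and far more reactive than the acylium ion, and the product is 5-bromo-4-(4-hydroxy-3-methoxybenzyl)benzene-1,3-diol F2. Two equivalents of PivCl with Et3N at −20 °C would then esterify the two less hindered phenols under steric control alone, giving 5.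

3. Step 10. Protonation of the electron-rich 4-hydroxystilbene may lead to oligomerisation, Friedel–Crafts cyclisation onto ring C or loss of alkene geometry before the lactone has closed. The fallback sets out from 12 and returns at 13. LiOH in degassed THF–water saponifies the methyl ester, and careful acidification to about pH 4 gives (R)-3-{2,4-dihydroxy-6-[(E)-2-(4-hydroxy-3-methoxyphenyl)ethenyl]phenyl}-3-(4-hydroxy-3-methoxyphenyl)propanoic acid F3. The acid is closed without acid catalysis by carbodiimide activation (EDC·HCl, dilute CH2Cl2–DMF, 0 °C). The six-membered closure onto the neighbouring hydroxyl should outpace intermolecular esterification, giving 13.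

Further compounds
F1 | step 6 | 5-bromo-4-[3-methoxy-4-(pivaloyloxy)phenyl]-2-oxo-2H-chromen-7-yl pivalate | O=C1C=C(c2ccc(OC(=O)C(C)(C)C)c(OC)c2)c2c(Br)cc(OC(=O)C(C)(C)C)cc2O1
F2 | step 1 | 5-bromo-4-(4-hydroxy-3-methoxybenzyl)benzene-1,3-diol | COc1cc(Cc2c(O)cc(O)cc2Br)ccc1O
F3 | step 10 | (R)-3-{2,4-dihydroxy-6-[(E)-2-(4-hydroxy-3-methoxyphenyl)ethenyl]phenyl}-3-(4-hydroxy-3-methoxyphenyl)propanoic acid | COc1cc(/C=C/c2cc(O)cc(O)c2[C@@H](c2ccc(O)c(OC)c2)CC(=O)O)ccc1O
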